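**Retrosynthetic overview**

- Feature: in the ten-membered ring (C1–C10), C8 (tertiary OH) and C9 (secondary OH) are neighbouring oxygenated carbons. C8 also bears the C17(C18)–C19 propionate arm of the γ-lactone (C7, C8, C17, C19, O). This array is what a [2,3]-Wittig shift of a C9–O–C19 allyl ether onto an O-substituted C8 leaves behind.
- Key disconnection C8–C9: tin–lithium exchange at C9 of the thirteen-membered 1-stannylalkyl allyl ether 40, then ring contraction to the ten-membered carbocycle 42 (C9–OH, acetal-protected C8–O, C8 isopropenyl).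
- 40 comes from seco acetate 38 by palladium-catalysed O–C19 closure. The C17=C8 geometry (C7 cis to C19) is taken from a 3-methyltetronate reduced to the Z-enediol. The C5=C6 chloroalkene comes from syn carboalumination–chlorination and retentive lithiation, C2 and C7 from CBS reductions, and C9 from a Felkin–Anh stannyllithium addition.
- Ring order: ring A (C1, C10–C14) by an auxiliary-controlled Diels–Alder reaction, then the thirteen-membered ether, the ten-membered ring, the γ-lactone (a silicon tether sets C17), and last the C13–C14 epoxide under C12–OH direction.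

Key step: step 24

Numbering: briarane numbering is used for all intermediates; β is the ring A face that carries the C15 methyl group, α the opposite face; PMBM = (4-methoxybenzyloxy)methyl.
Assumption: the [2,3] shift is taken to invert the lithium-bearing carbon as in acyclic cases, and PMBM chloride is taken as an available reagent.

**Step 1**
Reactants: 1 ethyl 2-(triphenylphosphoranylidene)propanoate; 2 glyoxylic acid (used as its monohydrate)
Product: 3 (E)-4-ethoxy-3-methyl-4-oxobut-2-enoic acid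
Conditions: CH2Cl2–MeOH, 0 °C → rt
Reagents that add atoms: none
Why: Wittig olefination with a stabilised ylide gives the E-alkene, which places the future C2 ester trans to the future C9 carboxyl group and supplies C9, C10, C1, C15 and C2.

**Step 2**
Reactants: 3 (E)-4-ethoxy-3-methyl-4-oxobut-2-enoic acid; 4 (S)-4-benzyl-2-oxazolidinone
Product: 6 ethyl (E)-4-[(S)-4-benzyl-2-oxooxazolidin-3-yl]-2-methyl-4-oxobut-2-enoate, via mixed pivalic anhydride 5 (not isolated)
Conditions: PivCl, Et3N, THF, −20 °C; then LiCl, 4, −20 °C → rt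
Reagents that add atoms: none
Why: N-acylation of the oxazolidinone through the mixed anhydride is the standard route to enoyl imides and leaves the E-alkene untouched.

**Step 3**
Reactants: 6 enoyl imide; 7 (E)-penta-1,3-diene
Product: 8 ethyl (1S,5S,6S)-6-[(S)-4-benzyl-2-oxooxazolidine-3-carbonyl]-1,5-dimethylcyclohex-3-ene-1-carboxylate (ring A; 15-Me β; C9 β; 20-Me β; C2 α)
Conditions: Et2AlCl (1.4 equiv), 7 (5 equiv), CH2Cl2, −78 → −30 °C
Reagents that add atoms: none
Why: In this auxiliary-controlled Diels–Alder reaction the aluminium-chelated imide outranks the ester, so the unsubstituted diene terminus (C14) bonds to the fully substituted C1 and C11 bonds to C10; the E-alkene fixes C2 trans to C9, the endo imide puts the C20 methyl cis to C9, and the benzyl group shields one face of the s-cis enoyl unit and so sets the absolute configuration.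

**Step 4**
Reactants: 8 Diels–Alder adduct
Product: 10 trans-fused C9–O–C2 γ-lactone of ring A (C12=C13 alkene; 15-Me and 20-Me β), via hydroxy ester 9 (not isolated)
Conditions: LiBH4, MeOH (1 equiv), Et2O, 0 °C; then CSA (cat.), CH2Cl2, rt
Reagents that add atoms: none
Why: Reductive imide cleavage by LiBH4 is faster than attack on the hindered tertiary ester, and acid-catalysed lactonisation of the C9 alcohol onto C2 touches no stereocentre and locks the C15 and C20 methyl groups axial on the β face.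

**Step 5**
Reactants: 10 ring A lactone
Product: 11 12α,13α-epoxy lactone
Conditions: mCPBA, NaHCO3, CH2Cl2, 0 °C
Reagents that add atoms: mCPBA, O=C(OO)c1cccc(Cl)c1
Why: Prilezhaev epoxidation should occur on the α face because the two axial methyl groups of the locked lactone cover the β face of the C12=C13 alkene, which sets the α C12–O bond.

**Step 6**
Reactants: 11 epoxy lactone
Product: 12 12α-hydroxy-13,14-ene lactone
Conditions: LiN(i-Pr)2 (3 equiv), THF, 0 °C → rt
Reagents that add atoms: none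
Why: The lithium amide epoxide-to-allylic-alcohol isomerisation is a syn β-elimination that needs an axial hydrogen cis to the oxirane oxygen, here only C14–Hα (C11–Hα is equatorial), so the C13–O bond breaks, the alkene moves to C13=C14 and the α C12–OH is kept.

**Step 7**
Reactants: 12 allylic alcohol
Product: 13 12α-tert-butyldimethylsilyloxy lactone
Conditions: TBSCl, imidazole, DMF, rt
Reagents that add atoms: TBSCl, CC(C)(C)[Si](C)(C)Cl
Why: Standard silylation protects the allylic alcohol against the organometallic steps that follow.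

**Step 8**
Reactants: 14 but-3-yn-1-ol
Product: 16 (E)-4-chloro-3-methylbut-3-en-1-ol, via alkenylalane 15 (not isolated)
Conditions: AlMe3 (3 equiv), Cp2ZrCl2 (0.25 equiv), CH2Cl2, 0 °C → rt; then NCS, THF, −30 °C
Reagents that add atoms: trimethylaluminium, C[Al](C)C; N-chlorosuccinimide, O=C1CCC(=O)N1Cl
Why: Negishi carboalumination adds methyl and aluminium syn across the terminal alkyne and chlorodealumination goes with retention, so chlorine ends cis to the C16 methyl group.

**Step 9**
Reactants: 16 chloroalkenol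
Product: 17 (E)-1-chloro-4-iodo-2-methylbut-1-ene
Conditions: I2, PPh3, imidazole, CH2Cl2, 0 °C
Reagents that add atoms: iodine, II
Why: Appel-type iodination of a primary alcohol is reliable and does not touch the vinyl chloride.

**Step 10**
Reactants: 17 iodide; 13 silyloxy lactone
Product: 19 C2 ketone with free C9H2OH (C3–C6 chloroalkenyl chain attached), via alkyllithium 18 (not isolated)
Conditions: 17, t-BuLi (2.0 equiv), Et2O–pentane, −78 °C; then 13, −78 °C; aq NH4Cl
Reagents that add atoms: none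
Why: Lithium–iodine exchange is faster than any reaction at the vinyl chloride, and the primary alkyllithium adds only once to the hindered lactone because the tetrahedral alkoxide survives at −78 °C, which forms C2–C3 (acylation of an organolithium by a lactone).

**Step 11**
Reactants: 19 hydroxy ketone
Product: 20 C9 triethylsilyl ether
Conditions: TESCl, imidazole, CH2Cl2, 0 °C
Reagents that add atoms: TESCl, CC[Si](Cl)(CC)CC
Why: Silylation traps the open hydroxy ketone form and frees the C2 carbonyl group for reduction.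

**Step 12**
Reactants: 20 ketone
Product: 21 (2S)-alcohol
Conditions: (R)-2-methyl-CBS-oxazaborolidine (0.2 equiv), catecholborane, toluene, −78 → −40 °C
Reagents that add atoms: none
Why: In this Corey–Bakshi–Shibata reduction the quaternary C1 is the large and C3H2 the small ketone substituent, so the R catalyst should give the 2S alcohol under reagent control, and catecholborane leaves the alkenes alone.

**Step 13**
Reactants: 21 alcohol
Product: 22 C2 tert-butyldimethylsilyl ether
Conditions: TBSOTf, 2,6-lutidine, CH2Cl2, 0 °C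
Reagents that add atoms: TBSOTf, CC(C)(C)[Si](C)(C)OS(=O)(=O)C(F)(F)F
Why: Silyl triflate silylation copes with the neopentyl-type secondary alcohol.

**Step 14**
Reactants: 22 chloroalkene; 23 diethyl oxalate
Product: 25 C7 keto C8 ethyl ester on the tetrasubstituted C5=C6 chloroalkene (C7 cis to C4), via chloroalkenyllithium 24 (not isolated)
Conditions: s-BuLi (1.1 equiv), THF–Et2O–pentane, −105 °C; cannulate into 23 (5 equiv), THF, −105 → −78 °C
Reagents that add atoms: none
Why: Deprotonation of the 1-chloroalkene at its only vinylic hydrogen gives a 1-chloroalkenyllithium that holds its configuration below −100 °C and is acylated with retention by excess oxalate, so C7 ends cis to C4 (acylation of an organolithium).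

**Step 15**
Reactants: 25 keto ester
Product: 26 (7S)-hydroxy ester
Conditions: 2-methyl-CBS-oxazaborolidine (0.3 equiv, enantiomer chosen for 7S), catecholborane, toluene, −78 °C
Reagents that add atoms: none
Why: In this Corey–Bakshi–Shibata reduction of the activated keto group the tetrasubstituted chloroalkenyl group is the large and the ester the small substituent, so the hand of the catalyst should set C7 of the 7S alcohol.

**Step 16**
Reactants: 26 hydroxy ester; 27 ethyl propanoate
Product: 30 3-methyltetronic acid (ring O7–C19–C17–C8–C7), via lithium enolate 28 (not isolated), via keto ester 29 (not isolated)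
Conditions: 27, LiN(i-Pr)2 (3.5 equiv each), THF, −78 °C; add 26, −78 → 0 °C; cold aq citric acid
Reagents that add atoms: none
Why: Crossed Claisen condensation at the C8 ester followed by lactonisation of the C7 alkoxide onto C19 (tetronic acid synthesis) brings in C17, C18 and C19, and C7 keeps its configuration because it is flanked first by an alkoxide and then by the tetronate anion.

**Step 17**
Reactants: 30 tetronic acid
Product: 31 C8-O-PMBM tetronate
Conditions: PMBMCl, i-Pr2NEt, CH2Cl2, 0 °C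
Reagents that add atoms: PMBM chloride, COc1ccc(COCCl)cc1
Why: O-alkylation of the vinylogous acid by a hard chloromethyl ether occurs at the C8 oxygen, and in the tetronate the ring fixes C7 cis to C19 on the C17=C8 double bond.

**Step 18**
Reactants: 31 tetronate
Product: 32 Z-enediol (C19H2OH and C7–OH; C8 enol ether)
Conditions: i-Bu2AlH (5 equiv), CH2Cl2, −78 → −20 °C; aq potassium sodium tartrate
Reagents that add atoms: none
Why: Exhaustive hydride reduction of an unsaturated lactone to the Z-enediol cleaves only the C19–O7 acyl bond, so the ring-enforced geometry is carried into the acyclic enol ether, and the non-acidic work-up avoids ionisation of the 3-alkoxyallyl alcohol.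

**Step 19**
Reactants: 32 enediol
Product: 33 C19 acetate
Conditions: AcCl (1.05 equiv), 2,4,6-collidine, CH2Cl2, −78 °C
Reagents that add atoms: acetyl chloride, CC(=O)Cl
Why: In this chemoselective acylation the unhindered primary C19 alcohol reacts ahead of the C7 alcohol, which sits between two fully substituted alkene carbons.

**Step 20**
Reactants: 33 acetate
Product: 34 C7 triethylsilyl ether
Conditions: TESOTf, 2,6-lutidine, CH2Cl2, −78 °C
Reagents that add atoms: TESOTf, CC[Si](CC)(CC)OS(=O)(=O)C(F)(F)F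
Why: Buffered silyl triflate silylation protects the hindered C7 alcohol, which would otherwise close a dihydrofuran in step 23.

**Step 21**
Reactants: 34 bis(triethylsilyl) ether
Product: 35 C9 aldehyde
Conditions: (COCl)2, DMSO, CH2Cl2, −78 → −40 °C; Et3N
Reagents that add atoms: none
Why: Swern oxidation converts primary triethylsilyl ethers directly into aldehydes while secondary triethylsilyl and tert-butyldimethylsilyl ethers survive, which frees C9 without an acidic deprotection.

**Step 22**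
Reactants: 35 aldehyde; 36 tributyltin hydride
Product: 38 (9S)-1-hydroxyalkylstannane, via tributylstannyllithium 37 (not isolated)
Conditions: 36, LiN(i-Pr)2, THF, 0 °C; then 35, −78 °C; aq NH4Cl at −78 °C
Reagents that add atoms: none
Why: 1,2-Addition of a stannyllithium to the aldehyde is far faster at −78 °C than attack on the acetate, and Felkin–Anh approach anti to the quaternary C1 and past C10–H should give the 9S carbinol.

**Step 23**
Reactants: 38 hydroxystannane acetate
Product: 40 thirteen-membered 1-stannylalkyl allyl ether (C9–O–C19; C17=C8 enol ether with C7 cis to C19), via ethylzinc alkoxide 39 (not isolated)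
Conditions: Et2Zn (1.0 equiv), THF, 0 °C; then Pd(OAc)2 (0.1 equiv), 2-(di-tert-butylphosphino)biphenyl (0.15 equiv), THF (2 mM), rt
Reagents that add atoms: none
Why: In this Tsuji–Trost allylic etherification the covalent zinc alkoxide cannot revert to aldehyde and stannyl anion as an alkali alkoxide would, the acetate ionises only on zerovalent palladium, and oxygen should attack the unsubstituted C19 terminus rather than the fully substituted C8, which closes the thirteen-membered ring with the C17=C8 geometry kept.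

**Step 24**
Reactants: 40 macrocyclic stannyl ether
Product: 42 ten-membered C9 alcohol bearing C8-O-PMBM and C8 isopropenyl, via C9 organolithium 41 (not isolated)
Conditions: n-BuLi (1.1 equiv), THF, −78 °C; aq NH4Cl
Reagents that add atoms: none
Why: Proposed new method: n-BuLi attacks tin, expels Bu4Sn and leaves the configurationally stable C9 α-alkoxyalkyllithium 41 with retention, and the carbanion lobe opposite to lithium bonds to C8 while the C17=C8 π bond moves to C17=C19 and the O–C19 σ bond breaks, a six-electron suprafacial [2,3] shift through a five-centre envelope (C9, O, C19, C17, C8). The closest known reactions are the Still–Wittig rearrangement of stannylalkyl allyl ethers and the [2,3]-Wittig contraction of thirteen-membered allylic ethers to ten-membered carbocycles; what is new is the fully substituted, alkoxy-bearing terminus, which is polarised in the right sense (C8 is the oxocarbenium-like end of the enol ether) but is hindered and electron-rich. The ten-membered ring (C1–C10) closes by ring contraction, with O, C19 and C17 leaving the ring, so both reacting ends are already held together. C9 is set by the 9S stannane through retention in the exchange and inversion in the shift, and C8 by the enol ether geometry (C7 cis to C19) with C10 exo on the envelope, where the C10–C1···C6–C7 tether spans both termini in a gauche arrangement. The step needs the exchange to outrun deprotonation at C7–H and C19–H and any attack on the chloroalkene, and the [2,3] path to outrun the [1,2] shift: exchange at an α-alkoxystannane is fast at −78 °C, 40 holds no carbonyl group, the tetrasubstituted vinyl chloride has no vinylic hydrogen, and low temperature disfavours the radical-pair [1,2] path.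

**Step 25**
Reactants: 42 C9 alcohol
Product: 43 C8,C9-bis-O-PMBM ether
Conditions: PMBMCl, i-Pr2NEt, Bu4NI (cat.), 1,2-dichloroethane, 50 °C
Reagents that add atoms: PMBM chloride, COc1ccc(COCCl)cc1
Why: Acetal protection under amine base keeps the C9 hydroxyl, which is also γ to C19, from competing with the C7 hydroxyl in the later lactonisation.

**Step 26**
Reactants: 43 bis-acetal
Product: 44 C7 alcohol
Conditions: PPTS (cat.), MeOH–CH2Cl2, 0 °C
Reagents that add atoms: none
Why: Mild acid-catalysed methanolysis removes the triethylsilyl ether and leaves the tert-butyldimethylsilyl ethers and the acetals in place.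

**Step 27**
Reactants: 44 C7 alcohol
Product: 46 six-membered oxasilinane (O7–SiMe2–C19–C17–C8–C7), via dimethylsilyl ether 45 (not isolated)
Conditions: (HMe2Si)2NH, neat, rt, then evacuate; Pt2[(CH2=CHSiMe2)2O]3 (0.5 mol %), toluene, 40 °C
Reagents that add atoms: 1,1,3,3-tetramethyldisilazane, C[SiH](C)N[SiH](C)C
Why: In the platinum-catalysed intramolecular hydrosilylation silicon goes to the unsubstituted C19, and the ring should form through the chair with C9 and the C18 methyl group equatorial, which delivers hydrogen to C17 so that the methyl group ends cis to the C8 oxygen as in the target.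

**Step 28**
Reactants: 46 oxasilinane
Product: 47 C7,C19-diol
Conditions: H2O2 (30 % aq), KF, KHCO3, THF–MeOH, rt
Reagents that add atoms: hydrogen peroxide, OO
Why: Tamao–Fleming oxidation replaces the C19–Si bond by C19–OH without touching C17, and the buffered medium spares the acetals and silyl ethers.

**Step 29**
Reactants: 47 diol
Product: 49 γ-lactone (C7–O–C19), via lactol 48 (not isolated)
Conditions: TEMPO (0.2 equiv), PhI(OAc)2 (2.5 equiv), CH2Cl2, rt
Reagents that add atoms: none
Why: TEMPO-catalysed oxidative lactonisation of a 1,4-diol oxidises the primary C19 alcohol first, the aldehyde is trapped by C7–OH as the lactol, and this is oxidised on under non-basic conditions that do not epimerise C17.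

**Step 30**
Reactants: 49 lactone
Product: 50 C2,C12-diol
Conditions: HF·pyridine, pyridine, THF, 0 °C → rt
Reagents that add atoms: none
Why: Buffered fluoride desilylation removes both tert-butyldimethylsilyl ethers and leaves the acetals, the lactone and the chloroalkene alone.

**Step 31**
Reactants: 50 diol
Product: 51 13α,14α-epoxide
Conditions: VO(acac)2 (5 mol %), t-BuOOH, CH2Cl2, 0 °C
Reagents that add atoms: tert-butyl hydroperoxide, CC(C)(C)OO
Why: Hydroxyl-directed vanadium-catalysed epoxidation delivers oxygen to C13=C14 syn to the α C12–OH, and the electron-poor tetrasubstituted chloroalkene has no free directing hydroxyl nearby.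

**Step 32**
Reactants: 51 epoxy diol
Product: 52 C2,C12-diacetate
Conditions: Ac2O, pyridine, DMAP (cat.), CH2Cl2, 0 °C
Reagents that add atoms: acetic anhydride, CC(=O)OC(C)=O
Why: Standard acetylation meets only the two free secondary hydroxyl groups because O8 and O9 are still protected.

**Step 33**
Reactants: 52 diacetate
Product: 53 CNP0255641.1
Conditions: DDQ, CH2Cl2–pH 7 buffer, 0 °C → rt
Reagents that add atoms: none
Why: Oxidative cleavage of 4-methoxybenzyl-type acetals by DDQ works at the remote benzylic position under neutral conditions, so the hindered C8 and C9 oxygens are freed without harm to the epoxide, acetates, lactone or chloroalkene.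

**Compound list**

1 | ethyl 2-(triphenylphosphoranylidene)propanoate | CCOC(=O)C(C)=P(c1ccccc1)(c1ccccc1)c1ccccc1 | starting material
2 | glyoxylic acid | O=CC(=O)O | starting material
3 | (E)-4-ethoxy-3-methyl-4-oxobut-2-enoic acid | CCOC(=O)/C(C)=C/C(=O)O | intermediate
4 | (S)-4-benzyl-2-oxazolidinone | O=C1N[C@@H](Cc2ccccc2)CO1 | starting material
5 | mixed pivalic anhydride of 3 | CCOC(=O)/C(C)=C/C(=O)OC(=O)C(C)(C)C | intermediate
6 | enoyl imide | CCOC(=O)/C(C)=C/C(=O)N1[C@@H](Cc2ccccc2)COC1=O | intermediate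
7 | (E)-penta-1,3-diene | C/C=C/C=C | starting material
8 | ring A Diels–Alder adduct | C1=C[C@H](C)[C@H](C(=O)N2[C@@H](Cc3ccccc3)COC2=O)[C@@](C)(C(=O)OCC)C1 | intermediate
9 | C9 hydroxy C2 ethyl ester | C1=C[C@H](C)[C@H](CO)[C@@](C)(C(=O)OCC)C1 | intermediate
10 | trans-fused ring A lactone | C1=C[C@H](C)[C@@H]2COC(=O)[C@@]2(C)C1 | intermediate
11 | 12α,13α-epoxy lactone | [C@H]12O[C@H]1[C@H](C)[C@@H]3COC(=O)[C@@]3(C)C2 | intermediate
12 | 12α-hydroxy-13,14-ene lactone | O[C@H]1[C@H](C)[C@@H]2COC(=O)[C@@]2(C)C=C1 | intermediate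
13 | 12α-silyloxy lactone | CC(C)(C)[Si](C)(C)O[C@H]1[C@H](C)[C@@H]2COC(=O)[C@@]2(C)C=C1 | intermediate
14 | but-3-yn-1-ol | C#CCCO | starting material
15 | alkenylalane | C[Al](C)OCC/C(C)=C/[Al](C)C | intermediate
16 | (E)-4-chloro-3-methylbut-3-en-1-ol | OCC/C(C)=C/Cl | intermediate
17 | (E)-1-chloro-4-iodo-2-methylbut-1-ene | ICC/C(C)=C/Cl | intermediate
18 | alkyllithium | [Li]CC/C(C)=C/Cl | intermediate
19 | C2 ketone, C9 alcohol | CC(C)(C)[Si](C)(C)O[C@H]1[C@H](C)[C@H](CO)[C@@](C)(C(=O)CC/C(C)=C/Cl)C=C1 | intermediate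
20 | C9 triethylsilyl ether | CC(C)(C)[Si](C)(C)O[C@H]1[C@H](C)[C@H](CO[Si](CC)(CC)CC)[C@@](C)(C(=O)CC/C(C)=C/Cl)C=C1 | intermediate
21 | (2S)-alcohol | CC(C)(C)[Si](C)(C)O[C@H]1[C@H](C)[C@H](CO[Si](CC)(CC)CC)[C@@](C)([C@@H](O)CC/C(C)=C/Cl)C=C1 | intermediate
22 | C2 silyl ether | CC(C)(C)[Si](C)(C)O[C@H]1[C@H](C)[C@H](CO[Si](CC)(CC)CC)[C@@](C)([C@@H](O[Si](C)(C)C(C)(C)C)CC/C(C)=C/Cl)C=C1 | intermediate
23 | diethyl oxalate | CCOC(=O)C(=O)OCC | starting material
24 | C6 chloroalkenyllithium | CC(C)(C)[Si](C)(C)O[C@H]1[C@H](C)[C@H](CO[Si](CC)(CC)CC)[C@@](C)([C@@H](O[Si](C)(C)C(C)(C)C)CC/C(C)=C(/Cl)[Li])C=C1 | intermediate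
25 | C7 keto ester | CC(C)(C)[Si](C)(C)O[C@H]1[C@H](C)[C@H](CO[Si](CC)(CC)CC)[C@@](C)([C@@H](O[Si](C)(C)C(C)(C)C)CC/C(C)=C(/Cl)C(=O)C(=O)OCC)C=C1 | intermediate
26 | (7S)-hydroxy ester | CC(C)(C)[Si](C)(C)O[C@H]1[C@H](C)[C@H](CO[Si](CC)(CC)CC)[C@@](C)([C@@H](O[Si](C)(C)C(C)(C)C)CC/C(C)=C(/Cl)[C@@H](O)C(=O)OCC)C=C1 | intermediate
27 | ethyl propanoate | CCC(=O)OCC | starting material
28 | lithium enolate of 27 | CC=C(OCC)O[Li] | intermediate
29 | C7 hydroxy C8 keto C19 ester | CC(C)(C)[Si](C)(C)O[C@H]1[C@H](C)[C@H](CO[Si](CC)(CC)CC)[C@@](C)([C@@H](O[Si](C)(C)C(C)(C)C)CC/C(C)=C(/Cl)[C@@H](O)C(=O)C(C)C(=O)OCC)C=C1 | intermediate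
30 | 3-methyltetronic acid | CC(C)(C)[Si](C)(C)O[C@H]1[C@H](C)[C@H](CO[Si](CC)(CC)CC)[C@@](C)([C@@H](O[Si](C)(C)C(C)(C)C)CC/C(C)=C(/Cl)[C@H]2OC(=O)C(C)=C2O)C=C1 | intermediate
31 | C8-O-PMBM tetronate | CC(C)(C)[Si](C)(C)O[C@H]1[C@H](C)[C@H](CO[Si](CC)(CC)CC)[C@@](C)([C@@H](O[Si](C)(C)C(C)(C)C)CC/C(C)=C(/Cl)[C@H]2OC(=O)C(C)=C2OCOCc2ccc(OC)cc2)C=C1 | intermediate
32 | Z-enediol | CC(C)(C)[Si](C)(C)O[C@H]1[C@H](C)[C@H](CO[Si](CC)(CC)CC)[C@@](C)([C@@H](O[Si](C)(C)C(C)(C)C)CC/C(C)=C(/Cl)[C@@H](O)/C(OCOCc2ccc(OC)cc2)=C(/C)CO)C=C1 | intermediate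
33 | C19 acetate | CC(C)(C)[Si](C)(C)O[C@H]1[C@H](C)[C@H](CO[Si](CC)(CC)CC)[C@@](C)([C@@H](O[Si](C)(C)C(C)(C)C)CC/C(C)=C(/Cl)[C@@H](O)/C(OCOCc2ccc(OC)cc2)=C(/C)COC(C)=O)C=C1 | intermediate
34 | C7 triethylsilyl ether | CC(C)(C)[Si](C)(C)O[C@H]1[C@H](C)[C@H](CO[Si](CC)(CC)CC)[C@@](C)([C@@H](O[Si](C)(C)C(C)(C)C)CC/C(C)=C(/Cl)[C@@H](O[Si](CC)(CC)CC)/C(OCOCc2ccc(OC)cc2)=C(/C)COC(C)=O)C=C1 | intermediate
35 | C9 aldehyde | CC(C)(C)[Si](C)(C)O[C@H]1[C@H](C)[C@H](C=O)[C@@](C)([C@@H](O[Si](C)(C)C(C)(C)C)CC/C(C)=C(/Cl)[C@@H](O[Si](CC)(CC)CC)/C(OCOCc2ccc(OC)cc2)=C(/C)COC(C)=O)C=C1 | intermediate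
36 | tributyltin hydride | CCCC[SnH](CCCC)CCCC | starting material
37 | tributylstannyllithium | [Li][Sn](CCCC)(CCCC)CCCC | intermediate
38 | (9S)-hydroxystannane acetate | CC(C)(C)[Si](C)(C)O[C@H]1[C@H](C)[C@H]([C@@H](O)[Sn](CCCC)(CCCC)CCCC)[C@@](C)([C@@H](O[Si](C)(C)C(C)(C)C)CC/C(C)=C(/Cl)[C@@H](O[Si](CC)(CC)CC)/C(OCOCc2ccc(OC)cc2)=C(/C)COC(C)=O)C=C1 | intermediate
39 | ethylzinc alkoxide of 38 | CC(C)(C)[Si](C)(C)O[C@H]1[C@H](C)[C@H]([C@@H](O[Zn]CC)[Sn](CCCC)(CCCC)CCCC)[C@@](C)([C@@H](O[Si](C)(C)C(C)(C)C)CC/C(C)=C(/Cl)[C@@H](O[Si](CC)(CC)CC)/C(OCOCc2ccc(OC)cc2)=C(/C)COC(C)=O)C=C1 | intermediate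
40 | thirteen-membered stannyl allyl ether (key-step precursor) | CC(C)(C)[Si](C)(C)O[C@H]1[C@H](C)[C@@H]2[C@H]([Sn](CCCC)(CCCC)CCCC)OC/C(C)=C(OCOCc3ccc(OC)cc3)\[C@H](O[Si](CC)(CC)CC)/C(Cl)=C(/C)CC[C@H](O[Si](C)(C)C(C)(C)C)[C@@]2(C)C=C1 | intermediate
41 | C9 organolithium | CC(C)(C)[Si](C)(C)O[C@H]1[C@H](C)[C@@H]2[C@H]([Li])OC/C(C)=C(OCOCc3ccc(OC)cc3)\[C@H](O[Si](CC)(CC)CC)/C(Cl)=C(/C)CC[C@H](O[Si](C)(C)C(C)(C)C)[C@@]2(C)C=C1 | intermediate
42 | ten-membered C9 alcohol (key-step product) | CC(C)(C)[Si](C)(C)O[C@H]1[C@H](C)[C@@H]2[C@H](O)[C@](OCOCc3ccc(OC)cc3)(C(C)=C)[C@H](O[Si](CC)(CC)CC)/C(Cl)=C(/C)CC[C@H](O[Si](C)(C)C(C)(C)C)[C@@]2(C)C=C1 | intermediate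
43 | C8,C9-bis-O-PMBM ether | CC(C)(C)[Si](C)(C)O[C@H]1[C@H](C)[C@@H]2[C@H](OCOCc3ccc(OC)cc3)[C@](OCOCc3ccc(OC)cc3)(C(C)=C)[C@H](O[Si](CC)(CC)CC)/C(Cl)=C(/C)CC[C@H](O[Si](C)(C)C(C)(C)C)[C@@]2(C)C=C1 | intermediate
44 | C7 alcohol | CC(C)(C)[Si](C)(C)O[C@H]1[C@H](C)[C@@H]2[C@H](OCOCc3ccc(OC)cc3)[C@](OCOCc3ccc(OC)cc3)(C(C)=C)[C@H](O)/C(Cl)=C(/C)CC[C@H](O[Si](C)(C)C(C)(C)C)[C@@]2(C)C=C1 | intermediate
45 | C7 dimethylsilyl ether | CC(C)(C)[Si](C)(C)O[C@H]1[C@H](C)[C@@H]2[C@H](OCOCc3ccc(OC)cc3)[C@](OCOCc3ccc(OC)cc3)(C(C)=C)[C@H](O[SiH](C)C)/C(Cl)=C(/C)CC[C@H](O[Si](C)(C)C(C)(C)C)[C@@]2(C)C=C1 | intermediate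
46 | oxasilinane | CC(C)(C)[Si](C)(C)O[C@H]1[C@H](C)[C@@H]2[C@H](OCOCc3ccc(OC)cc3)[C@@]3(OCOCc4ccc(OC)cc4)[C@H](O[Si](C)(C)C[C@@H]3C)/C(Cl)=C(/C)CC[C@H](O[Si](C)(C)C(C)(C)C)[C@@]2(C)C=C1 | intermediate
47 | C7,C19-diol | CC(C)(C)[Si](C)(C)O[C@H]1[C@H](C)[C@@H]2[C@H](OCOCc3ccc(OC)cc3)[C@](OCOCc3ccc(OC)cc3)([C@@H](C)CO)[C@H](O)/C(Cl)=C(/C)CC[C@H](O[Si](C)(C)C(C)(C)C)[C@@]2(C)C=C1 | intermediate
48 | lactol | CC(C)(C)[Si](C)(C)O[C@H]1[C@H](C)[C@@H]2[C@H](OCOCc3ccc(OC)cc3)[C@@]3(OCOCc4ccc(OC)cc4)[C@H](OC(O)[C@@H]3C)/C(Cl)=C(/C)CC[C@H](O[Si](C)(C)C(C)(C)C)[C@@]2(C)C=C1 | intermediate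
49 | γ-lactone | CC(C)(C)[Si](C)(C)O[C@H]1[C@H](C)[C@@H]2[C@H](OCOCc3ccc(OC)cc3)[C@@]3(OCOCc4ccc(OC)cc4)[C@H](OC(=O)[C@@H]3C)/C(Cl)=C(/C)CC[C@H](O[Si](C)(C)C(C)(C)C)[C@@]2(C)C=C1 | intermediate
50 | C2,C12-diol | O[C@H]1[C@H](C)[C@@H]2[C@H](OCOCc3ccc(OC)cc3)[C@@]3(OCOCc4ccc(OC)cc4)[C@H](OC(=O)[C@@H]3C)/C(Cl)=C(/C)CC[C@H](O)[C@@]2(C)C=C1 | intermediate
51 | 13α,14α-epoxy diol | O[C@H]1[C@H](C)[C@@H]2[C@H](OCOCc3ccc(OC)cc3)[C@@]3(OCOCc4ccc(OC)cc4)[C@H](OC(=O)[C@@H]3C)/C(Cl)=C(/C)CC[C@H](O)[C@@]2(C)[C@H]2O[C@@H]12 | intermediate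
52 | C2,C12-diacetate | CC(=O)O[C@H]1[C@H](C)[C@@H]2[C@H](OCOCc3ccc(OC)cc3)[C@@]3(OCOCc4ccc(OC)cc4)[C@H](OC(=O)[C@@H]3C)/C(Cl)=C(/C)CC[C@H](OC(C)=O)[C@@]2(C)[C@H]2O[C@@H]12 | intermediate
53 | CNP0255641.1 | CC(=O)O[C@H]1[C@H](C)[C@@H]2[C@H](O)[C@@]3(O)[C@H](OC(=O)[C@@H]3C)/C(Cl)=C(/C)CC[C@H](OC(C)=O)[C@@]2(C)[C@H]2O[C@@H]12 | target

**Totals**

Total step count: 33. Longest linear sequence: 31 steps (steps 1–7 and 10–33).

**Steps most likely to fail**

1. **Step 24 (key step).**
   - What may go wrong: the C9 carbanion may be quenched by proton transfer from C7–H or C19–H. It may migrate by the [1,2] path. The hindered, electron-rich C8 terminus may not accept it, so that only protodestannylation is seen. The wrong face of C8 may be chosen.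
   - Fallback (known chemistry): the C8–C9 bond and the ten-membered ring are made by a palladium/diethylzinc umpolung allylation that sets out from aldehyde 35. Pd(PPh3)4 with excess Et2Zn turns the C19 acetate into the allyl(ethyl)zinc species F1. F1 adds through its γ-carbon C8 to the C9 aldehyde in a six-membered cyclic transition state, as γ-alkoxyallylmetal reagents do when they give 1,2-diol monoethers. This comes back to the route at 42.

2. **Step 23.**
   - What may go wrong: the acetate on the tetrasubstituted enol ether alkene may ionise too slowly. Oxygen may attack C8 instead of C19. The allyl complex may lose its geometry by π–σ–π isomerisation. Oligomerisation may compete with ring closure.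
   - Fallback: the metal-catalysed closure is replaced by the acid-catalysed imidate etherification that is the usual O-alkylation of 1-hydroxyalkylstannanes. It sets out from 38. Methanolysis (K2CO3, MeOH, 0 °C) gives the C9,C19-diol F2. Cl3CCN with catalytic DBU gives the primary trichloroacetimidate F3. Catalytic TMSOTf at −78 °C under high dilution closes the ether and comes back at 40.

3. **Step 18.**
   - What may go wrong: reduction may stop at the lactol, which then dehydrates to a 3-alkoxyfuran on work-up. The aluminium Lewis acid may ionise the allylic oxygen.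
   - Fallback: the ring is opened before any hydride is used. It sets out from 31. Me(MeO)NH·HCl with i-PrMgCl gives the Z-hydroxy Weinreb amide F4. TESOTf with 2,6-lutidine gives its C7 silyl ether F5. i-Bu2AlH at −78 °C gives the enal F6. NaBH4 in MeOH gives the allylic alcohol F7. Acetylation (AcCl, collidine) comes back at 34.

**Further compounds**

F1 | step 24 | allyl(ethyl)zinc aldehyde | CC(C)(C)[Si](C)(C)O[C@H]1[C@H](C)[C@H](C=O)[C@@](C)([C@@H](O[Si](C)(C)C(C)(C)C)CC/C(C)=C(/Cl)[C@@H](O[Si](CC)(CC)CC)/C(OCOCc2ccc(OC)cc2)=C(/C)C[Zn]CC)C=C1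
F2 | step 23 | C9,C19-diol (hydroxystannane) | CC(C)(C)[Si](C)(C)O[C@H]1[C@H](C)[C@H]([C@@H](O)[Sn](CCCC)(CCCC)CCCC)[C@@](C)([C@@H](O[Si](C)(C)C(C)(C)C)CC/C(C)=C(/Cl)[C@@H](O[Si](CC)(CC)CC)/C(OCOCc2ccc(OC)cc2)=C(/C)CO)C=C1
F3 | step 23 | C19 trichloroacetimidate | CC(C)(C)[Si](C)(C)O[C@H]1[C@H](C)[C@H]([C@@H](O)[Sn](CCCC)(CCCC)CCCC)[C@@](C)([C@@H](O[Si](C)(C)C(C)(C)C)CC/C(C)=C(/Cl)[C@@H](O[Si](CC)(CC)CC)/C(OCOCc2ccc(OC)cc2)=C(/C)COC(=N)C(Cl)(Cl)Cl)C=C1
F4 | step 18 | Z-hydroxy Weinreb amide | CC(C)(C)[Si](C)(C)O[C@H]1[C@H](C)[C@H](CO[Si](CC)(CC)CC)[C@@](C)([C@@H](O[Si](C)(C)C(C)(C)C)CC/C(C)=C(/Cl)[C@@H](O)/C(OCOCc2ccc(OC)cc2)=C(/C)C(=O)N(C)OC)C=C1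
F5 | step 18 | C7 silyl ether of the Weinreb amide | CC(C)(C)[Si](C)(C)O[C@H]1[C@H](C)[C@H](CO[Si](CC)(CC)CC)[C@@](C)([C@@H](O[Si](C)(C)C(C)(C)C)CC/C(C)=C(/Cl)[C@@H](O[Si](CC)(CC)CC)/C(OCOCc2ccc(OC)cc2)=C(/C)C(=O)N(C)OC)C=C1
F6 | step 18 | C19 enal | CC(C)(C)[Si](C)(C)O[C@H]1[C@H](C)[C@H](CO[Si](CC)(CC)CC)[C@@](C)([C@@H](O[Si](C)(C)C(C)(C)C)CC/C(C)=C(/Cl)[C@@H](O[Si](CC)(CC)CC)/C(OCOCc2ccc(OC)cc2)=C(/C)C=O)C=C1
F7 | step 18 | C19 allylic alcohol | CC(C)(C)[Si](C)(C)O[C@H]1[C@H](C)[C@H](CO[Si](CC)(CC)CC)[C@@](C)([C@@H](O[Si](C)(C)C(C)(C)C)CC/C(C)=C(/Cl)[C@@H](O[Si](CC)(CC)CC)/C(OCOCc2ccc(OC)cc2)=C(/C)CO)C=C1
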